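in all of them: Z 1.1 M; J 120 mM (held); time 2.5 h

| flask | X |
|---|---|
| ochre | 0.0120 M |
| green | 0.0200 M |
| red | 0.0400 M |
| grey | 0.0800 M |

1. [D.G] at the end for ochre, green, red, grey, in this order
2. the shape of the row from first to last (falls, then rises / rises, then falls / rises all the way / hardly changes / falls all the way)

- at the start none of E is dissolved
- "hardly changes" means that all values lie within two and a half points (for a concentration: within two and a half percent of the largest)
- run time (ochre): 2.5 h

    Z → D (k1 = 1.8 × 10⁻⁴ s⁻¹)
    E → G (k2 = 1.9 × 10⁻⁴ s⁻¹)
    D + G → D.G (k3 = 9.8 × 10⁻⁴ M⁻¹ s⁻¹)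
    J ⇌ E, rate k4*(csat - [E]) (k4 = 0.0049 s⁻¹, csat = 120 mM)
    D + X → D.X (k5 = 1.2 × 10⁻⁴ M⁻¹ s⁻¹)

1. The easy step is E. It levels at 0.116 M after a lag of about 3.27 min, so G is made at 2.19 × 10⁻⁵ M s⁻¹, which comes to 0.193 M in 2.5 h. [X] appears nowhere in that sum.

2. For a first round I ignore what D.G takes from D, so [D] at the end is 0.882 M. The loss of G is pseudo-first-order in G, with k3[D] as its constant, so [G] sits near the quasi-steady value of feed/(k3[D]), which is 0.0254 M. That leaves [D.G] at 0.168 M.

3. I put that answer back. [D] becomes 0.714 M and [G] becomes 0.0313 M, which gives [D.G] of 0.162 M. G lasts 23.8 min, shorter than the run, so the steady value may be used.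

4. Now I turn the question round: what would make the row leave its margin of 0.00405 M? If X removes some D, [G] rises in proportion and [D.G] falls by the same amount. So [D.G] falls by the D removed times [G]/[D], the pass-through, which is 0.0439. This ratio is the thing to watch in a repeat.

5. Leaving the margin would take 0.0922 M more D removed in grey than in ochre. That is more than the difference of 0.0680 M in charged X.

6. With my first [D] curve, a fraction 0.549 of X remains, so grey loses 0.00135 M of [D.G] against ochre. I expect the row to hardly change.

The forecast gives 0.16 M, 0.16 M, 0.1595 M, 0.1585 M, and hardly changes, a little below my [D.G], on the ground that “X removes only a few hundredths of a molar of D at most”.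

The run gives 0.160 M, 0.160 M, 0.160 M, 0.159 M: hardly changes, as the forecast has it. Taking the turning of D + X into D.X out of grey leaves its [D.G] within the margin. Grey ends with [D.X] at 2.95 % of the Z charged, and the pass-through puts its loss at about 0.894 % of its [D.G]. Ochre ends with 0.450 %, and the same ratio puts its loss at 0.136 %.

The rate constants were drawn at random within sensible limits; the flask was simulated.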